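The readings were computed on assumed constants; noise was put on by code.

- Don't let a fitted target curve answer two questions at once: who catches the material, and what later happens to what was caught. Solve the first at the start of the flask and the second at its end.

| flask | starting material | first nucleophile | second nucleophile | temperature | remark | time |
|---|---|---|---|---|---|---|
| alder | 0.064 M | 0.18 M (in portions, 4) | 0.15 M | 20 °C | run made earlier; portions every 25 h |  |
| cedar | 0.099 M | 0.18 M (in portions, 4) | 0.15 M | 31 °C | run made earlier; portions every 25 h |  |
| south-west | 0.10 M | 0.180 M (in portions, 4) | 0.150 M | 25 °C | the portions of first nucleophile follow each other after 25 h, the first at the start | 4.0 d |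
| north-west | 0.15 M | 0.180 M | 0.150 M | 25 °C | everything together at the start | 4.0 d |

| run | time / h | target / % | other capture product / % |
|---|---|---|---|
| alder | 6.00 | 1 | 5 |
| alder | 15.0 | 2 | 14 |
| alder | 20.0 | 3 | 21 |
| alder | 30.0 | 11 | 33 |
| alder | 40.0 | 17 | 40 |
| alder | 50.0 | 17 | 45 |
| cedar | 6.00 | 7 | 19 |
| cedar | 15.0 | 11 | 47 |
| cedar | 20.0 | 13 | 55 |
| cedar | 30.0 | 13 | 58 |
| cedar | 40.0 | 18 | 62 |
| cedar | 50.0 | 11 | 61 |

(scatter of a reading: 2 percentage points)

- the winner by share of target in all that became target or other capture product or side product or over-reaction product; "neither" if no more than 2 percentage points parts them (south-west / north-west / neither)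
- share of target in all that became target or other capture product or side product or over-reaction product, south-west
- share of target in all that became target or other capture product or side product or over-reaction product, north-west

- in percentages every species weighs as the starting material in it: one side product counts as two
- a reading or a percentage of target counts all its forms, free or not

- Start with the capture ratio, your selectivity factor: target gained over other capture product gained, divided by first over second nucleophile present. Take each nucleophile's presence from its charge.
- In the cedar run at 6.00 h, one portion gives 1.23.
- In the alder run from 20.0 h to 40.0 h, a span the second portion enters at 25 h, reckoning two portions gives 1.23. Both are readings with wide scatter, but they span the temperature asked, so take that ratio at 25 °C.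
- Now define the capture share: target plus over-reaction product, as a fraction of those two plus other capture product. With the whole charge in, as in north-west, it is 59.6%.
- With one portion in, south-west starts at 26.9%. By 20.0 h, before the second portion, the cedar run had captured 68.0% of its starting material and the alder run 24.0%, so south-west should stay nearer its low end.
- At the late end, cedar's target reads 18% at 40.0 h and 11% at 50.0 h, with a scatter of 2 percentage points, a warning that target may move on to over-reaction product. The shares asked should therefore fall below these capture shares, by an amount these readings price poorly. I commit to north-west.
- The forecast also says north-west, with 29% for south-west and 48% for north-west, on the ground that “Portioning therefore starves target”; these are not my capture shares.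
- The flasks give north-west: 17.5% for south-west and 27.1% for north-west.

    starting material → intermediate (k = 1.12 × 10⁻⁵ s⁻¹, Ea = 92.0 kJ mol⁻¹)
    first nucleophile + intermediate → target (k = 4.47 × 10⁻⁴ M⁻¹ s⁻¹, Ea = 72.0 kJ mol⁻¹)
    second nucleophile + intermediate → other capture product (k = 4.41 × 10⁻⁴ M⁻¹ s⁻¹, Ea = 55.0 kJ mol⁻¹)
    starting material + intermediate → side product (k = 6.55 × 10⁻⁵ M⁻¹ s⁻¹, Ea = 84.0 kJ mol⁻¹)
    crystals ⇌ target, rate k5*(cs5 - [target]) while solid is left; crystals form when [target] > cs5 (solubility = 47.0 mM, k = 6.76 × 10⁻⁴ s⁻¹)
    target → over-reaction product (k = 2.58 × 10⁻⁶ s⁻¹, Ea = 113 kJ mol⁻¹)
    (constants at 25 °C)

- At 4.00 d, north-west has 58.4% of its first and 58.8% of its second nucleophile left, so their ratio is still near the charged one, and the capture share built up in that flask, 54.8%, can stand beside my 59.6%; south-west's, built up over its portions, is 33.1%. In north-west at that time, dissolved target is made at 0.198 of the rate at which it is used up, with 23.5% over-reaction product beside 26.5% target.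
- Second flask: north-west read at 40 h has the same charges, so the capture share I reckon is again 59.6%. Computed, the capture share built up in that flask by then is 54.8%, with a target share of 40.7%.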